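**Retrosynthetic overview**

1. Germacrane locants are used throughout: ring C1–C10, lactone O6–C12(=O)–C11(=C13)–C7, C14 on C10, C15 on C4. The last C–C bond made is C5–C6, by chromium/nickel-mediated addition of a C5 alkenyl iodide to a C6 aldehyde, which closes the ten-membered ring.
2. Enabling feature: C6 is the allylic carbinol carbon next to the C4=C5 alkene, and O6 and O8 are both γ to the C12 carboxyl through C7. The acyl group can therefore be parked on O8 as a temporary cis-γ-lactone and handed to O6 once the C6 alkoxide exists. Both ring alkenes (C1=C10, C4=C5) are cis within the ring and fold the chain.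
3. C7–C8, with both stereocentres, comes from a syn-selective, catalyst-controlled 2-(methoxycarbonyl)allylboration/lactonization of a C8 aldehyde (fragment C plus the C8–C5 chain).
4. C1=C10 comes from an E-selective Wittig reaction of a formyl ylide (fragment B; C14 enters as CHO). C4=C5–I comes from the iodoform/malonate route to an (E)-β-iodoacrylic acid (fragment A).
5. Ring order: temporary 8,12-γ-lactone (step 17), then the ten-membered carbocycle and the 6,12-γ-lactone together (step 20), with the 8,12-lactone opened in the same flask.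

Key step: step 20

Remark on the chemistry: the target is (6R,7R,8R); both ring alkenes are E by CIP but cis within the ring. The catalyst enantiomer in step 17 is chosen by analogy with simple allylboronates for delivery to the Si face of the aldehyde.

**Route**

Step 1
Reactants: 1 diethyl propanedioate (diethyl malonate); 2 2-(2-bromoethyl)-1,3-dioxolane
Product: 3 diethyl 2-[2-(1,3-dioxolan-2-yl)ethyl]propanedioate
Conditions: NaH, THF/DMF, 0 → 60 °C (1 in excess)
Reagents that add atoms: none
Why: Malonic ester alkylation (SN2 of the sodium enolate on a primary bromide), with excess malonate to suppress dialkylation; it joins C4/C15 to C3–C1.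

Step 2
Reactants: 3 diethyl 2-[2-(1,3-dioxolan-2-yl)ethyl]propanedioate
Product: 4 diethyl 2-(diiodomethyl)-2-[2-(1,3-dioxolan-2-yl)ethyl]propanedioate
Conditions: NaH, CHI3, Et2O, reflux
Reagents that add atoms: iodoform, IC(I)I
Why: C-alkylation of the substituted malonate anion by iodoform is the established entry to diiodomethyl malonates and brings in C5.

Step 3
Reactants: 4 diethyl 2-(diiodomethyl)-2-[2-(1,3-dioxolan-2-yl)ethyl]propanedioate
Product: 5 (2E)-2-[2-(1,3-dioxolan-2-yl)ethyl]-3-iodoprop-2-enoic acid
Conditions: KOH, EtOH/H2O (3:1), reflux; then cold 1 M HCl to pH 3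
Reagents that add atoms: potassium hydroxide, [K+].[OH-]
Why: Saponification followed by decarboxylative loss of iodide (Grob-type fragmentation of the malonate dianion) is known to give (E)-3-iodo-2-alkylacrylic acids, so iodine ends up trans to the carboxyl (later C15) and cis to the C3 chain, which fixes the C4=C5 geometry.

Step 4
Reactants: 5 (2E)-2-[2-(1,3-dioxolan-2-yl)ethyl]-3-iodoprop-2-enoic acid
Product: 6 (2E)-2-[2-(1,3-dioxolan-2-yl)ethyl]-3-iodoprop-2-en-1-ol
Conditions: LiAlH4, Et2O, 0 °C
Reagents that add atoms: none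
Why: Hydride reduction of the conjugated acid to the allylic alcohol, which at 0 °C should leave the alkenyl iodide and the acetal intact, as with the 2-methyl analogue.

Step 5
Reactants: 6 (2E)-2-[2-(1,3-dioxolan-2-yl)ethyl]-3-iodoprop-2-en-1-ol
Product: 7 (2E)-2-[2-(1,3-dioxolan-2-yl)ethyl]-3-iodoprop-2-en-1-yl acetate
Conditions: Ac2O, pyridine, DMAP (cat.), CH2Cl2, 0 °C → rt
Reagents that add atoms: acetic anhydride, CC(=O)OC(C)=O
Why: Standard DMAP-catalysed acylation installs the C15 acetate of the target at the outset.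

Step 6
Reactants: 7 (2E)-2-[2-(1,3-dioxolan-2-yl)ethyl]-3-iodoprop-2-en-1-yl acetate
Product: 8 (2E)-2-(iodomethylidene)-5-oxopentyl acetate (fragment A)
Conditions: 1 M aq. HCl/THF (1:3), rt
Reagents that add atoms: water, O
Why: Acid-catalysed acetal hydrolysis unmasks the C1 aldehyde under conditions too mild to cleave the allylic acetate.

Step 7
Reactants: 9 (3-bromopropoxy)(tert-butyl)dimethylsilane
Product: 10 {3-[(tert-butyldimethylsilyl)oxy]propyl}triphenylphosphonium bromide
Conditions: PPh3, MeCN, reflux
Reagents that add atoms: triphenylphosphine, c1ccc(cc1)P(c1ccccc1)c1ccccc1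
Why: SN2 quaternization of triphenylphosphine by a primary bromide.

Step 8
Reactants: 10 {3-[(tert-butyldimethylsilyl)oxy]propyl}triphenylphosphonium bromide
Product: 12 4-[(tert-butyldimethylsilyl)oxy]-2-(triphenyl-λ5-phosphanylidene)butanal (fragment B), via phosphonium ylide 11 (not isolated)
Conditions: KOtBu, THF, 0 °C; HCO2Et, 0 °C → rt
Reagents that add atoms: ethyl formate, CCOC=O
Why: C-formylation of a non-stabilized ylide by a formate ester, the released ethoxide deprotonating the acylphosphonium ion to the stabilized formyl ylide that carries C14 (CHO), C10, C9 and C8.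

Step 9
Reactants: 8 (2E)-2-(iodomethylidene)-5-oxopentyl acetate; 12 4-[(tert-butyldimethylsilyl)oxy]-2-(triphenyl-λ5-phosphanylidene)butanal
Product: 13 (2E,5E)-8-[(tert-butyldimethylsilyl)oxy]-6-formyl-2-(iodomethylidene)oct-5-en-1-yl acetate
Conditions: toluene, 90 °C
Reagents that add atoms: none
Why: Wittig olefination with an α-substituted formyl-stabilized ylide is reliably E-selective (CHO trans to C2, so C2 cis to C9), which sets the C1=C10 geometry, and the deactivated product enal should not react further.

Step 10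
Reactants: 13 (2E,5E)-8-[(tert-butyldimethylsilyl)oxy]-6-formyl-2-(iodomethylidene)oct-5-en-1-yl acetate
Product: 14 (2E,5E)-8-[(tert-butyldimethylsilyl)oxy]-6-(hydroxymethyl)-2-(iodomethylidene)oct-5-en-1-yl acetate
Conditions: NaBH4, CeCl3·7H2O, MeOH, −40 °C
Reagents that add atoms: none
Why: Luche 1,2-reduction of the enal is chemoselective over the acetate and the alkenyl iodide and frees the C14 hydroxyl alone.

Step 11
Reactants: 14 (2E,5E)-8-[(tert-butyldimethylsilyl)oxy]-6-(hydroxymethyl)-2-(iodomethylidene)oct-5-en-1-yl acetate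
Product: 15 (2E,6E)-6-[(acetyloxy)methyl]-2-{2-[(tert-butyldimethylsilyl)oxy]ethyl}-7-iodohepta-2,6-dien-1-yl 2-methylpropanoate
Conditions: i-PrCOCl, pyridine, DMAP (cat.), CH2Cl2, 0 °C
Reagents that add atoms: 2-methylpropanoyl chloride, CC(C)C(=O)Cl
Why: Acylation of the only free hydroxyl places the isobutyrate on C14, so the two acyl groups of the target are differentiated by construction.

Step 12
Reactants: 15 (2E,6E)-6-[(acetyloxy)methyl]-2-{2-[(tert-butyldimethylsilyl)oxy]ethyl}-7-iodohepta-2,6-dien-1-yl 2-methylpropanoate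
Product: 16 (2E,6E)-6-[(acetyloxy)methyl]-2-(2-hydroxyethyl)-7-iodohepta-2,6-dien-1-yl 2-methylpropanoate
Conditions: HF·pyridine, pyridine/THF, 0 °C → rt
Reagents that add atoms: none
Why: Fluoride-mediated cleavage of the primary silyl ether under mildly acidic conditions that leave both esters in place.

Step 13
Reactants: 16 (2E,6E)-6-[(acetyloxy)methyl]-2-(2-hydroxyethyl)-7-iodohepta-2,6-dien-1-yl 2-methylpropanoate
Product: 17 (2E,6E)-6-[(acetyloxy)methyl]-7-iodo-2-(2-oxoethyl)hepta-2,6-dien-1-yl 2-methylpropanoate
Conditions: Dess–Martin periodinane, NaHCO3, CH2Cl2, 0 °C; used crude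
Reagents that add atoms: none
Why: Buffered Dess–Martin oxidation should give the β,γ-unsaturated C8 aldehyde without moving the C1=C10 alkene into conjugation.

Step 14
Reactants: 18 [(tert-butyldimethylsilyl)oxy]acetaldehyde; 19 methyl prop-2-enoate (methyl acrylate)
Product: 20 methyl 4-[(tert-butyldimethylsilyl)oxy]-3-hydroxy-2-methylidenebutanoate (racemic)
Conditions: DABCO (0.3 equiv), neat, rt
Reagents that add atoms: none
Why: Morita–Baylis–Hillman reaction assembles C6, C7, C11, C12 and C13; the racemic carbinol centre is erased in step 16.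

Step 15
Reactants: 20 methyl 4-[(tert-butyldimethylsilyl)oxy]-3-hydroxy-2-methylidenebutanoate
Product: 21 methyl 3-(acetyloxy)-4-[(tert-butyldimethylsilyl)oxy]-2-methylidenebutanoate (racemic)
Conditions: Ac2O, pyridine, DMAP (cat.), CH2Cl2, 0 °C → rt
Reagents that add atoms: acetic anhydride, CC(=O)OC(C)=O
Why: Acetylation turns the allylic alcohol into a leaving group for π-allyl chemistry.

Step 16
Reactants: 21 methyl 3-(acetyloxy)-4-[(tert-butyldimethylsilyl)oxy]-2-methylidenebutanoate
Product: 22 methyl (2E)-4-[(tert-butyldimethylsilyl)oxy]-2-[(4,4,5,5-tetramethyl-1,3,2-dioxaborolan-2-yl)methyl]but-2-enoate (fragment C)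
Conditions: B2pin2, Pd2(dba)3 (2.5 mol%), DMSO, 50 °C
Reagents that add atoms: bis(pinacolato)diboron, CC1(C)OB(OC1(C)C)B1OC(C)(C)C(C)(C)O1
Why: Zerovalent-palladium-catalysed allylic borylation of a Morita–Baylis–Hillman acetate goes through the π-allyl complex, puts boron on the unsubstituted terminus and gives the enoate with the C6 substituent trans to the ester and cis to CH2B.

Step 17
Reactants: 17 (2E,6E)-6-[(acetyloxy)methyl]-7-iodo-2-(2-oxoethyl)hepta-2,6-dien-1-yl 2-methylpropanoate; 22 methyl (2E)-4-[(tert-butyldimethylsilyl)oxy]-2-[(4,4,5,5-tetramethyl-1,3,2-dioxaborolan-2-yl)methyl]but-2-enoate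
Product: 24 (2E,6E)-6-[(acetyloxy)methyl]-2-{[(2R,3S)-3-{[(tert-butyldimethylsilyl)oxy]methyl}-4-methylidene-5-oxooxolan-2-yl]methyl}-7-iodohepta-2,6-dien-1-yl 2-methylpropanoate, via pinacol borate ester 23 (not isolated)
Conditions: (S)-TRIP [(S)-3,3′-bis(2,4,6-triisopropylphenyl)-1,1′-binaphthyl-2,2′-diyl hydrogen phosphate] (10 mol%), 4 Å MS, toluene, −30 °C → rt, then 40 °C
Reagents that add atoms: none
Why: Proposed new method: the chiral phosphoric acid should hydrogen-bond to the pseudo-axial boronate oxygen and the formyl hydrogen and so accelerate and face-differentiate the closed six-membered chair allylboration, in which the C6 substituent (cis to CH2B in 22) sits axial and gives the syn adduct (C7 and C8 set together, Si-face attack giving 8R), after which borate 23 closes the cis-γ-lactone with loss of the methoxy group; the closest known reactions are the chiral-phosphoric-acid-catalysed allyl- and crotylboration of aldehydes with pinacol boronates and the achiral acid-catalysed 2-(alkoxycarbonyl)allylboration/lactonization.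

Step 18
Reactants: 24 the cis-lactone silyl ether from step 17
Product: 25 (2E,6E)-6-[(acetyloxy)methyl]-2-{[(2R,3S)-3-(hydroxymethyl)-4-methylidene-5-oxooxolan-2-yl]methyl}-7-iodohepta-2,6-dien-1-yl 2-methylpropanoate
Conditions: HF·pyridine, pyridine/THF, 0 °C
Reagents that add atoms: none
Why: Desilylation in a weakly acidic medium frees the C6 hydroxyl while keeping the lactone on O8 (no alkoxide is formed that could start the acyl shift early).

Step 19
Reactants: 25 the hydroxymethyl cis-lactone from step 18
Product: 26 (2E,6E)-6-[(acetyloxy)methyl]-2-{[(2R,3R)-3-formyl-4-methylidene-5-oxooxolan-2-yl]methyl}-7-iodohepta-2,6-dien-1-yl 2-methylpropanoate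
Conditions: Dess–Martin periodinane, NaHCO3, CH2Cl2, 0 °C; filtered and used at once
Reagents that add atoms: none
Why: Dess–Martin oxidation under buffered, non-basic conditions should deliver the C6 aldehyde without epimerizing C7 or moving the exocyclic alkene.

Step 20
Reactants: 26 the formyl cis-lactone alkenyl iodide from step 19
Product: 29 CNP0312458.1 (target), via chromium 6-alkoxide of the 8,12-olide 27 (not isolated), via chromium 8-alkoxide of the 6,12-olide 28 (not isolated)
Conditions: CrCl2 (10 equiv), NiCl2 (0.2 equiv), degassed DMSO/THF (3:1), 26 added by syringe pump to 2 mM, rt, then 40 °C; aq. sodium serinate work-up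
Reagents that add atoms: none
Why: Zerovalent nickel should insert into the C5–I bond with retention of alkene geometry and pass the alkenyl group to trivalent chromium, which adds to the C6 aldehyde (Nozaki–Hiyama–Kishi macrocyclization, closest known type: chromium/nickel closures of nine- to eleven-membered carbocycles) in a 10-exo-trig closure that the two ring-cis alkenes and the cis-lactone (C6 and C9 on one face) make feasible at high dilution. The only new stereocentre, C6, is controlled by C7: the bond should form anti to the C7–C11 bond (Felkin–Anh, sp2 carbon perpendicular) with the chromium-bound carbonyl oxygen turned outward, anti to C7–C8, which gives 6R. The chromium alkoxide 27 then sits gauche to C11 and attacks C12 (5-exo-trig) through a 2,6-dioxabicyclo[2.2.1]heptane tetrahedral intermediate, whose collapse with loss of O8 moves the acyl group to O6 (28); this is the known translactonization of hydroxy γ-lactones, here expected to run from a cis-β,γ-disubstituted to a trans-fused γ-lactone. The step needs chemoselectivity for the aldehyde over the lactone, the acrylate and the two allylic esters, which the non-basic, carbonyl-selective alkenylchromium provides, and it needs C7 to stay intact, which the neutral medium secures. Aqueous work-up protonates O8 and should give 29 with no protecting-group step.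

**Compound list**

1 | diethyl propanedioate | CCOC(=O)CC(=O)OCC | starting material
2 | 2-(2-bromoethyl)-1,3-dioxolane | BrCCC1OCCO1 | starting material
3 | diethyl 2-[2-(1,3-dioxolan-2-yl)ethyl]propanedioate | CCOC(=O)C(CCC1OCCO1)C(=O)OCC | intermediate
4 | diethyl 2-(diiodomethyl)-2-[2-(1,3-dioxolan-2-yl)ethyl]propanedioate | CCOC(=O)C(CCC1OCCO1)(C(I)I)C(=O)OCC | intermediate
5 | (2E)-2-[2-(1,3-dioxolan-2-yl)ethyl]-3-iodoprop-2-enoic acid | OC(=O)/C(CCC1OCCO1)=C/I | intermediate
6 | (2E)-2-[2-(1,3-dioxolan-2-yl)ethyl]-3-iodoprop-2-en-1-ol | OC/C(CCC1OCCO1)=C/I | intermediate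
7 | (2E)-2-[2-(1,3-dioxolan-2-yl)ethyl]-3-iodoprop-2-en-1-yl acetate | CC(=O)OC/C(CCC1OCCO1)=C/I | intermediate
8 | (2E)-2-(iodomethylidene)-5-oxopentyl acetate | CC(=O)OC/C(CCC=O)=C/I | intermediate
9 | (3-bromopropoxy)(tert-butyl)dimethylsilane | CC(C)(C)[Si](C)(C)OCCCBr | starting material
10 | {3-[(tert-butyldimethylsilyl)oxy]propyl}triphenylphosphonium bromide | CC(C)(C)[Si](C)(C)OCCC[P+](c1ccccc1)(c1ccccc1)c1ccccc1.[Br-] | intermediate
11 | tert-butyldimethyl[3-(triphenyl-λ5-phosphanylidene)propoxy]silane (ylide, not isolated) | CC(C)(C)[Si](C)(C)OCCC=P(c1ccccc1)(c1ccccc1)c1ccccc1 | intermediate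
12 | 4-[(tert-butyldimethylsilyl)oxy]-2-(triphenyl-λ5-phosphanylidene)butanal | CC(C)(C)[Si](C)(C)OCCC(C=O)=P(c1ccccc1)(c1ccccc1)c1ccccc1 | intermediate
13 | (2E,5E)-8-[(tert-butyldimethylsilyl)oxy]-6-formyl-2-(iodomethylidene)oct-5-en-1-yl acetate | CC(=O)OC/C(=C/I)CC/C=C(/C=O)CCO[Si](C)(C)C(C)(C)C | intermediate
14 | (2E,5E)-8-[(tert-butyldimethylsilyl)oxy]-6-(hydroxymethyl)-2-(iodomethylidene)oct-5-en-1-yl acetate | CC(=O)OC/C(=C/I)CC/C=C(/CO)CCO[Si](C)(C)C(C)(C)C | intermediate
15 | (2E,6E)-6-[(acetyloxy)methyl]-2-{2-[(tert-butyldimethylsilyl)oxy]ethyl}-7-iodohepta-2,6-dien-1-yl 2-methylpropanoate | CC(=O)OC/C(=C/I)CC/C=C(/COC(=O)C(C)C)CCO[Si](C)(C)C(C)(C)C | intermediate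
16 | (2E,6E)-6-[(acetyloxy)methyl]-2-(2-hydroxyethyl)-7-iodohepta-2,6-dien-1-yl 2-methylpropanoate | CC(=O)OC/C(=C/I)CC/C=C(/COC(=O)C(C)C)CCO | intermediate
17 | (2E,6E)-6-[(acetyloxy)methyl]-7-iodo-2-(2-oxoethyl)hepta-2,6-dien-1-yl 2-methylpropanoate | CC(=O)OC/C(=C/I)CC/C=C(/COC(=O)C(C)C)CC=O | intermediate
18 | [(tert-butyldimethylsilyl)oxy]acetaldehyde | CC(C)(C)[Si](C)(C)OCC=O | starting material
19 | methyl prop-2-enoate | C=CC(=O)OC | starting material
20 | methyl 4-[(tert-butyldimethylsilyl)oxy]-3-hydroxy-2-methylidenebutanoate (racemic) | C=C(C(=O)OC)C(O)CO[Si](C)(C)C(C)(C)C | intermediate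
21 | methyl 3-(acetyloxy)-4-[(tert-butyldimethylsilyl)oxy]-2-methylidenebutanoate (racemic) | C=C(C(=O)OC)C(OC(C)=O)CO[Si](C)(C)C(C)(C)C | intermediate
22 | methyl (2E)-4-[(tert-butyldimethylsilyl)oxy]-2-[(4,4,5,5-tetramethyl-1,3,2-dioxaborolan-2-yl)methyl]but-2-enoate | COC(=O)/C(CB1OC(C)(C)C(C)(C)O1)=C/CO[Si](C)(C)C(C)(C)C | intermediate
23 | O8-pinacolboryl syn adduct: open-chain methyl 2-methylidene ester bearing CH2OTBS on C7 and OBpin on C8, configured at C7 and C8 as in 24 (not isolated) | C=C(C(=O)OC)[C@@H](CO[Si](C)(C)C(C)(C)C)[C@H](OB1OC(C)(C)C(C)(C)O1)C/C(COC(=O)C(C)C)=C\CC/C(COC(C)=O)=C\I | intermediate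
24 | (2E,6E)-6-[(acetyloxy)methyl]-2-{[(2R,3S)-3-{[(tert-butyldimethylsilyl)oxy]methyl}-4-methylidene-5-oxooxolan-2-yl]methyl}-7-iodohepta-2,6-dien-1-yl 2-methylpropanoate (cis-lactone) | C=C1C(=O)O[C@H](C/C(COC(=O)C(C)C)=C\CC/C(COC(C)=O)=C\I)[C@@H]1CO[Si](C)(C)C(C)(C)C | intermediate
25 | (2E,6E)-6-[(acetyloxy)methyl]-2-{[(2R,3S)-3-(hydroxymethyl)-4-methylidene-5-oxooxolan-2-yl]methyl}-7-iodohepta-2,6-dien-1-yl 2-methylpropanoate | C=C1C(=O)O[C@H](C/C(COC(=O)C(C)C)=C\CC/C(COC(C)=O)=C\I)[C@@H]1CO | intermediate
26 | (2E,6E)-6-[(acetyloxy)methyl]-2-{[(2R,3R)-3-formyl-4-methylidene-5-oxooxolan-2-yl]methyl}-7-iodohepta-2,6-dien-1-yl 2-methylpropanoate | C=C1C(=O)O[C@H](C/C(COC(=O)C(C)C)=C\CC/C(COC(C)=O)=C\I)[C@@H]1C=O | intermediate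
27 | dichlorochromium (trivalent chromium) 6-alkoxide of the ten-membered cis-8,12-olide; 6R, C7 and C8 as in 29, both ring alkenes cis in the ring (not isolated) | C=C1C(=O)O[C@@H]2C/C(COC(=O)C(C)C)=C\CC/C(COC(C)=O)=C\[C@@H](O[Cr](Cl)Cl)[C@H]12 | intermediate
28 | dichlorochromium (trivalent chromium) 8-alkoxide of 29 (trans-6,12-olide; not isolated) | C=C1C(=O)O[C@@H]2/C=C(/COC(C)=O)CC/C=C(/COC(=O)C(C)C)C[C@@H](O[Cr](Cl)Cl)[C@@H]12 | intermediate
29 | CNP0312458.1: [(3aR,4R,6E,10E,11aR)-10-[(acetyloxy)methyl]-4-hydroxy-3-methylidene-2-oxo-2,3,3a,4,5,8,9,11a-octahydrocyclodeca[b]furan-6-yl]methyl 2-methylpropanoate | C=C1C(=O)O[C@@H]2/C=C(/COC(C)=O)CC/C=C(/COC(=O)C(C)C)C[C@@H](O)[C@@H]12 | target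

**Step count**

Total: 20 steps. Longest linear sequence: 15 steps (steps 1–6, 9–13, 17–20).

**Steps most likely to fail**

Step 17 (Proposed new method). The conjugated ester lowers the nucleophilicity of the allylboronate, so turnover under the chiral acid may be slow. The uncatalysed background path, or E/Z leakage of the boronate, could then erode the facial and syn selectivity. The fallback uses known chemistry and sets out from 17 and 22. The established achiral Lewis-acid-catalysed tandem allylboration/lactonization (Sc(OTf)3, toluene, 0 °C → rt), which is stereospecific for the cis series, would give the racemic cis-lactone. This is 24 together with its mirror-image lactone F1. The two would be separated by preparative supercritical-fluid chromatography on a chiral stationary phase, F1 discarded, and the route rejoined at 24.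

Step 20. Three things may go wrong: intermolecular addition may compete with ring closure, the alkenylchromium may add to the other face of the aldehyde, or the acyl shift may stop at alkoxide 27. The fallback sets out from 26 and decouples the three events. The chromium/nickel closure would be quenched cold so that the ring alcohol is isolated, in the unfavourable case as the 6S-hydroxy ten-membered cis-8,12-olide F2. Dess–Martin oxidation would give the ten-membered C6 ketone F3 (an enone with C4=C5). A reagent-controlled 1,2-reduction (oxazaborolidine/BH3·SMe2, using the catalyst enantiomer that delivers hydride to the face giving 6R) would then set the 6R-hydroxy ten-membered cis-8,12-olide F4. A separate, thermodynamically controlled lactone shift (DBU cat., CH2Cl2, rt) would bring F4 back to the route at 29.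

Step 19. Aldehyde 26 may decay during oxidation or handling by migration of the exocyclic C11=C13 alkene into the ring, by epimerization at C7, or by β-elimination of the lactone carboxylate. Before that, the lactone in 25 may shift to the free primary O6. The fallback carries C6 at the aldehyde oxidation level from the start. It sets out from 19 and commercial 2,2-dimethoxyacetaldehyde (COC(OC)C=O). Their Morita–Baylis–Hillman reaction (DABCO) would give methyl 3-hydroxy-4,4-dimethoxy-2-methylidenebutanoate F5. Acetylation would give methyl 3-(acetyloxy)-4,4-dimethoxy-2-methylidenebutanoate F6. Palladium-catalysed borylation as in step 16 would give methyl (2E)-4,4-dimethoxy-2-[(4,4,5,5-tetramethyl-1,3,2-dioxaborolan-2-yl)methyl]but-2-enoate F7. Allylboration/lactonization with 17 as in step 17 would give the dimethoxymethyl cis-lactone F8. Brief aqueous trifluoroacetic acid in CH2Cl2 at 0 °C would then unmask the aldehyde and rejoin the route at 26, which never passes through a free primary alcohol or a basic oxidation medium.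

Further compounds

F1 | step 17 | (2E,6E)-6-[(acetyloxy)methyl]-2-{[(2S,3R)-3-{[(tert-butyldimethylsilyl)oxy]methyl}-4-methylidene-5-oxooxolan-2-yl]methyl}-7-iodohepta-2,6-dien-1-yl 2-methylpropanoate (mirror image of 24) | C=C1C(=O)O[C@@H](C/C(COC(=O)C(C)C)=C\CC/C(COC(C)=O)=C\I)[C@H]1CO[Si](C)(C)C(C)(C)C
F2 | step 20 | 6S-hydroxy ten-membered cis-8,12-olide (C6 epimer of F4) | C=C1C(=O)O[C@@H]2C/C(COC(=O)C(C)C)=C\CC/C(COC(C)=O)=C\[C@H](O)[C@H]12
F3 | step 20 | ten-membered 6-oxo cis-8,12-olide | C=C1C(=O)O[C@@H]2C/C(COC(=O)C(C)C)=C\CC/C(COC(C)=O)=C\C(=O)[C@H]12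
F4 | step 20 | 6R-hydroxy ten-membered cis-8,12-olide (free alcohol of 27) | C=C1C(=O)O[C@@H]2C/C(COC(=O)C(C)C)=C\CC/C(COC(C)=O)=C\[C@@H](O)[C@H]12
F5 | step 19 | methyl 3-hydroxy-4,4-dimethoxy-2-methylidenebutanoate (racemic) | C=C(C(=O)OC)C(O)C(OC)OC
F6 | step 19 | methyl 3-(acetyloxy)-4,4-dimethoxy-2-methylidenebutanoate (racemic) | C=C(C(=O)OC)C(OC(C)=O)C(OC)OC
F7 | step 19 | methyl (2E)-4,4-dimethoxy-2-[(4,4,5,5-tetramethyl-1,3,2-dioxaborolan-2-yl)methyl]but-2-enoate | COC(=O)/C(CB1OC(C)(C)C(C)(C)O1)=C/C(OC)OC
F8 | step 19 | (2E,6E)-6-[(acetyloxy)methyl]-2-{[(2R,3R)-3-(dimethoxymethyl)-4-methylidene-5-oxooxolan-2-yl]methyl}-7-iodohepta-2,6-dien-1-yl 2-methylpropanoate | C=C1C(=O)O[C@H](C/C(COC(=O)C(C)C)=C\CC/C(COC(C)=O)=C\I)[C@@H]1C(OC)OC
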